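**Retrosynthetic overview**

1. Numbering: ring A = C1(Me2)–C2–C3(Br)–C4–C5(Me)(OH)–C6 (spiro); ring B = C6–C7=C8–C9(=C12HBr)–C10–C11. The strategy rests on the diene C7=C8–C9=C12, whose exocyclic C9=C12 bond carries bromine trans to C8; syn addition of a C8 alkenylpalladium to a C9≡C12 silylalkyne, followed by hydride capture, sets that geometry.
2. Target ⇐ axial C3 alcohol (SN2 to the equatorial bromide) ⇐ C3 ketone; C12–Br ⇐ C12–SiMe3 (ipso-bromodesilylation with retention).
3. Ring B (closed last, bond C8–C9) ⇐ ring A ketol with (Z)-2-iodovinyl and 4-trimethylsilylbut-3-ynyl groups on C6, by palladium/formate 6-exo-dig cyclisation.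
4. (Z)-Iodovinyl ⇐ iodoethynyl ⇐ ethynyl ⇐ formyl ⇐ allyl; C5 carbinol ⇐ methyl addition to the C5 carbonyl of a vinylogous silyl ester, steered by the axial ethynyl group and the syn-axial C1 methyl.
5. Quaternary C6 ⇐ enantioselective decarboxylative allylation of the C6-alkylated dimedone vinylogous ester; ring A is present from the start (dimedone).

Key step: step 13

Assumption: the allylation of step 5 is taken to follow the facial sense known for 2-alkylcyclohexanone enol carbonates, where the (S)-phosphinooxazoline leads to (S)-2-allyl-2-methylcyclohexanone. This calls for the (R)-ligand here, (R)-4-tert-butyl-2-{2-[bis(4-trifluoromethylphenyl)phosphino]-5-(trifluoromethyl)phenyl}-4,5-dihydrooxazole, written (R)-(CF3)3-t-BuPHOX.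

**Route**

Step 1
Reactants: 1 dimedone (5,5-dimethylcyclohexane-1,3-dione)
Product: 2 3-isobutoxy-5,5-dimethylcyclohex-2-en-1-one
Conditions: i-BuOH, TsOH·H2O (cat.), toluene, reflux, Dean–Stark trap
Reagents that add atoms: 2-methylpropan-1-ol, CC(C)CO
Why: Acid-catalysed enol etherification of the 1,3-dione with azeotropic removal of water gives the vinylogous ester, which masks the C3 carbonyl and leaves C6 as the kinetically acidic α′ position.

Step 2
Reactants: 3 4-(trimethylsilyl)but-3-yn-1-ol
Product: 4 4-(trimethylsilyl)but-3-yn-1-yl trifluoromethanesulfonate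
Conditions: Tf2O, 2,6-lutidine, CH2Cl2, −78 °C; used at once
Reagents that add atoms: triflic anhydride, O=S(=O)(OS(=O)(=O)C(F)(F)F)C(F)(F)F
Why: O-Sulfonylation of the primary alcohol with a hindered pyridine base gives the alkyl triflate, and the silylalkyne is inert to these conditions.

Step 3
Reactants: 2 3-isobutoxy-5,5-dimethylcyclohex-2-en-1-one; 4 4-(trimethylsilyl)but-3-yn-1-yl trifluoromethanesulfonate
Product: 6 rac-3-isobutoxy-5,5-dimethyl-6-[4-(trimethylsilyl)but-3-yn-1-yl]cyclohex-2-en-1-one, via lithium dienolate 5 (not isolated)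
Conditions: LiN(i-Pr)2, THF, −78 °C; then 4, −78 → −30 °C
Reagents that add atoms: none
Why: Stork–Danheiser kinetic α′-alkylation: the amide base removes a C6 proton, and the primary triflate should be reactive enough for SN2 at low temperature to outpace elimination to the enyne despite the neighbouring gem-dimethyl carbon.

Step 4
Reactants: 6 rac-3-isobutoxy-5,5-dimethyl-6-[4-(trimethylsilyl)but-3-yn-1-yl]cyclohex-2-en-1-one
Product: 8 allyl 5-isobutoxy-3,3-dimethyl-2-[4-(trimethylsilyl)but-3-yn-1-yl]cyclohexa-1,5-dien-1-yl carbonate, via lithium enolate 7 (not isolated)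
Conditions: LiN(i-Pr)2, THF, −78 °C; TMEDA, allyl chloroformate, −78 → 0 °C
Reagents that add atoms: allyl chloroformate, C=CCOC(=O)Cl
Why: The fully substituted, hindered C6 enolate is acylated on oxygen by the chloroformate, giving the allyl enol carbonate (enolate O-acylation).

Step 5
Reactants: 8 allyl 5-isobutoxy-3,3-dimethyl-2-[4-(trimethylsilyl)but-3-yn-1-yl]cyclohexa-1,5-dien-1-yl carbonate
Product: 10 (S)-6-allyl-3-isobutoxy-5,5-dimethyl-6-[4-(trimethylsilyl)but-3-yn-1-yl]cyclohex-2-en-1-one, via allylpalladium enolate 9 (not isolated)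
Conditions: Pd2(dba)3 (2.5 mol %), (R)-(CF3)3-t-BuPHOX (6.5 mol %), toluene, 25 °C
Reagents that add atoms: none
Why: Decarboxylative asymmetric allylic alkylation (Tsuji–Trost type): zerovalent palladium ionises the allyl carbonate, CO2 is lost, and the chiral phosphinooxazoline–palladium enolate forms the C6–allyl bond on one enolate face by inner-sphere reductive elimination, which sets the quaternary C6 stereocentre next to the gem-dimethyl carbon.

Step 6
Reactants: 10 (S)-6-allyl-3-isobutoxy-5,5-dimethyl-6-[4-(trimethylsilyl)but-3-yn-1-yl]cyclohex-2-en-1-one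
Product: 11 (S)-3-isobutoxy-5,5-dimethyl-6-[(E)-prop-1-en-1-yl]-6-[4-(trimethylsilyl)but-3-yn-1-yl]cyclohex-2-en-1-one
Conditions: RuHCl(CO)(PPh3)3 (5 mol %), toluene, 90 °C
Reagents that add atoms: none
Why: Ruthenium hydride-catalysed alkene isomerisation (hydrometallation and β-hydride elimination) moves the terminal double bond one position to the more stable propenyl group and stops there because C6 is quaternary.

Step 7
Reactants: 11 (S)-3-isobutoxy-5,5-dimethyl-6-[(E)-prop-1-en-1-yl]-6-[4-(trimethylsilyl)but-3-yn-1-yl]cyclohex-2-en-1-one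
Product: 13 (R)-4-isobutoxy-6,6-dimethyl-2-oxo-1-[4-(trimethylsilyl)but-3-yn-1-yl]cyclohex-3-ene-1-carbaldehyde, via vicinal diol 12 (not isolated)
Conditions: OsO4 (2 mol %), NaIO4, 2,6-lutidine, 1,4-dioxane/H2O, 20 °C
Reagents that add atoms: osmium tetroxide, O=[Os](=O)(=O)=O; sodium periodate, [Na+].[O-]I(=O)(=O)=O (re-oxidant and source of the oxygen that osmium passes on)
Why: Lemieux–Johnson oxidation: OsO4 should dihydroxylate the electron-rich propenyl group in preference to the push–pull vinylogous ester alkene and the alkyne, and periodate cleaves the diol to the C7 aldehyde.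

Step 8
Reactants: 13 (R)-4-isobutoxy-6,6-dimethyl-2-oxo-1-[4-(trimethylsilyl)but-3-yn-1-yl]cyclohex-3-ene-1-carbaldehyde
Product: 15 (R)-4-ethynyl-5,5-dimethyl-4-[4-(trimethylsilyl)but-3-yn-1-yl]cyclohexane-1,3-dione, via ethynyl vinylogous ester 14 (not isolated)
Conditions: Me3SiCHN2, LiN(i-Pr)2, THF, −78 → 0 °C; then 2 M HCl, THF, 25 °C
Reagents that add atoms: (trimethylsilyl)diazomethane, C[Si](C)(C)C=[N+]=[N-]; water, O
Why: Colvin rearrangement (addition of the lithiated diazomethane to the aldehyde, loss of lithium silanolate and N2, 1,2-hydride shift) gives the terminal alkyne without alkoxide or fluoride, so the alkynylsilane survives, and aqueous acid then hydrolyses the vinylogous ester to the 1,3-dione.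

Step 9
Reactants: 15 (R)-4-ethynyl-5,5-dimethyl-4-[4-(trimethylsilyl)but-3-yn-1-yl]cyclohexane-1,3-dione
Product: 16 (R)-6-ethynyl-5,5-dimethyl-3-[(triisopropylsilyl)oxy]-6-[4-(trimethylsilyl)but-3-yn-1-yl]cyclohex-2-en-1-one
Conditions: i-Pr3SiOTf, Et3N, CH2Cl2, −78 °C
Reagents that add atoms: triisopropylsilyl trifluoromethanesulfonate, CC(C)[Si](OS(=O)(=O)C(F)(F)F)(C(C)C)C(C)C
Why: O-Silylation of the dione enolate (silyl enol ether formation) should take place at the C3 oxygen, remote from the quaternary C6, and the bulky silyl group should not migrate in the cold, so C5 stays the only free carbonyl.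

Step 10
Reactants: 16 (R)-6-ethynyl-5,5-dimethyl-3-[(triisopropylsilyl)oxy]-6-[4-(trimethylsilyl)but-3-yn-1-yl]cyclohex-2-en-1-one
Product: 18 (3S,4R)-4-ethynyl-3-hydroxy-3,5,5-trimethyl-4-[4-(trimethylsilyl)but-3-yn-1-yl]cyclohexan-1-one, via carbinol silyl enol ether 17 (not isolated)
Conditions: MeLi, CeCl3, THF, −78 °C; aq. NH4Cl at −78 °C; then HF·pyridine, pyridine, THF, 0 °C
Reagents that add atoms: methyllithium, [Li]C
Why: Organocerium 1,2-addition to the C5 carbonyl (Stork–Danheiser-type addition to a vinylogous silyl ester) should occur on the face of the slim pseudoaxial ethynyl group because the other face is blocked by the syn-axial C1 methyl, which puts the new methyl cis to the ethynyl arm and the hydroxyl cis to the butynyl arm; buffered HF then cleaves the O–Si bond of the silyl enol ether without ionising the tertiary allylic alcohol and without touching the alkynyl C–Si bond.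

Step 11
Reactants: 18 (3S,4R)-4-ethynyl-3-hydroxy-3,5,5-trimethyl-4-[4-(trimethylsilyl)but-3-yn-1-yl]cyclohexan-1-one
Product: 19 (3S,4R)-3-hydroxy-4-(iodoethynyl)-3,5,5-trimethyl-4-[4-(trimethylsilyl)but-3-yn-1-yl]cyclohexan-1-one
Conditions: N-iodomorpholine hydroiodide, CuI (5 mol %), THF, 20 °C
Reagents that add atoms: N-iodomorpholine hydroiodide, I[NH+]1CCOCC1.[I-]
Why: Copper acetylide-mediated electrophilic iodination acts only on the terminal C–H alkyne, so the silyl-capped alkyne, the ketone and the tertiary alcohol are left alone (iodination of a terminal alkyne).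

Step 12
Reactants: 19 (3S,4R)-3-hydroxy-4-(iodoethynyl)-3,5,5-trimethyl-4-[4-(trimethylsilyl)but-3-yn-1-yl]cyclohexan-1-one
Product: 20 (3S,4S)-3-hydroxy-4-[(Z)-2-iodoethenyl]-3,5,5-trimethyl-4-[4-(trimethylsilyl)but-3-yn-1-yl]cyclohexan-1-one
Conditions: 2-nitrobenzenesulfonohydrazide, Et3N, THF/i-PrOH, 20 °C
Reagents that add atoms: none
Why: Diimide, formed from the sulfonohydrazide, delivers two hydrogens to one face of the activated iodoalkyne (diimide cis-reduction) and so gives the Z iodoalkene, while the hindered silylalkyne and the carbonyl should react much more slowly.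

Step 13
Reactants: 20 (3S,4S)-3-hydroxy-4-[(Z)-2-iodoethenyl]-3,5,5-trimethyl-4-[4-(trimethylsilyl)but-3-yn-1-yl]cyclohexan-1-one
Product: 24 (5S,6S)-5-hydroxy-1,1,5-trimethyl-9-[(E)-(trimethylsilyl)methylidene]spiro[5.5]undec-7-en-3-one, via alkenylpalladium iodide 21 (not isolated), via dienylpalladium iodide 22 (not isolated), via dienylpalladium hydride 23 (not isolated)
Conditions: Pd(PPh3)4 (10 mol %), HCO2Na, DMF, 80 °C
Reagents that add atoms: none
Why: Zerovalent palladium inserts into the C8–I bond with retention, and the alkenylpalladium iodide 21 adds syn across C9≡C12, so that C8–C9 forms and palladium ends on C12 cis to C8 (22). This is a reductive Heck-type alkyne carbopalladation with formate as hydride donor, a known way to stereodefined exocyclic 1,3-dienes. Ring B closes in the 6-exo-dig mode, since the 7-endo alternative cannot reach the syn-coplanar four-centre geometry. Exchange of iodide for formate and loss of CO2 give hydride 23, and C–H reductive elimination puts hydrogen on C12 with retention, so silicon ends trans to C8; no stereocentre is formed, only this alkene geometry. The Z iodoalkene is needed so that C6 and C9 end cis on C7=C8, and the quaternary C6 holds both arms close, which should let ring closure outrun direct hydride reduction of the C8–Pd bond. Excess formate should capture the α-silyl alkenylpalladium before it isomerises or inserts again, and the ketone and free tertiary alcohol should be inert to the weakly basic medium.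

Step 14
Reactants: 24 (5S,6S)-5-hydroxy-1,1,5-trimethyl-9-[(E)-(trimethylsilyl)methylidene]spiro[5.5]undec-7-en-3-one
Product: 25 (5S,6S)-9-[(E)-bromomethylidene]-5-hydroxy-1,1,5-trimethylspiro[5.5]undec-7-en-3-one
Conditions: NBS, MeCN, −20 → 0 °C, dark
Reagents that add atoms: N-bromosuccinimide, O=C1CCC(=O)N1Br
Why: Electrophilic ipso-bromodesilylation: bromine attacks C12, the positive charge developing at C9 is stabilised by the β-silicon and by allylic delocalisation, and loss of silicon from this open, non-bridged species after least-motion rotation should give the bromoalkene with retention, i.e. bromine trans to C8.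

Step 15
Reactants: 25 (5S,6S)-9-[(E)-bromomethylidene]-5-hydroxy-1,1,5-trimethylspiro[5.5]undec-7-en-3-one
Product: 26 (3S,5S,6S)-9-[(E)-bromomethylidene]-1,1,5-trimethylspiro[5.5]undec-7-ene-3,5-diol
Conditions: LiBH(s-Bu)3, THF, −78 °C; aq. NH4Cl
Reagents that add atoms: none
Why: Sterically controlled ketone reduction: the bulky hydride attacks the C3 carbonyl from the equatorial side, away from the syn-axial C1 methyl and C5 hydroxyl, which gives the axial C3 alcohol cis to the C5 hydroxyl.

Step 16
Reactants: 26 (3S,5S,6S)-9-[(E)-bromomethylidene]-1,1,5-trimethylspiro[5.5]undec-7-ene-3,5-diol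
Product: 28 (3R,5S,6S)-3-bromo-9-[(E)-bromomethylidene]-1,1,5-trimethylspiro[5.5]undec-7-en-5-ol (target), via alkoxyphosphonium bromide 27 (not isolated)
Conditions: CBr4, PPh3, 2,6-lutidine, CH2Cl2, 0 → 25 °C
Reagents that add atoms: carbon tetrabromide, BrC(Br)(Br)Br
Why: Appel reaction: only the secondary alcohol forms the alkoxyphosphonium ion (the tertiary one is too hindered, and being cis it cannot attack from the back), and bromide displaces it by SN2 with inversion, giving the equatorial C3 bromide trans to the C5 hydroxyl.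

**Compound list**

1 | dimedone (5,5-dimethylcyclohexane-1,3-dione) | CC1(C)CC(=O)CC(=O)C1 | starting material
2 | 3-isobutoxy-5,5-dimethylcyclohex-2-en-1-one | CC(C)COC1=CC(=O)CC(C)(C)C1 | intermediate
3 | 4-(trimethylsilyl)but-3-yn-1-ol | C[Si](C)(C)C#CCCO | starting material
4 | 4-(trimethylsilyl)but-3-yn-1-yl trifluoromethanesulfonate | C[Si](C)(C)C#CCCOS(=O)(=O)C(F)(F)F | intermediate
5 | lithium 5-isobutoxy-3,3-dimethylcyclohexa-1,5-dien-1-olate (C6 enolate of 2) | CC(C)COC1=CC(O[Li])=CC(C)(C)C1 | intermediate (not isolated)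
6 | rac-3-isobutoxy-5,5-dimethyl-6-[4-(trimethylsilyl)but-3-yn-1-yl]cyclohex-2-en-1-one | CC(C)COC1=CC(=O)C(CCC#C[Si](C)(C)C)C(C)(C)C1 | intermediate
7 | lithium enolate of 6 (C5–O–Li, C5=C6) | CC(C)COC1=CC(O[Li])=C(CCC#C[Si](C)(C)C)C(C)(C)C1 | intermediate (not isolated)
8 | allyl 5-isobutoxy-3,3-dimethyl-2-[4-(trimethylsilyl)but-3-yn-1-yl]cyclohexa-1,5-dien-1-yl carbonate | CC(C)COC1=CC(OC(=O)OCC=C)=C(CCC#C[Si](C)(C)C)C(C)(C)C1 | intermediate
9 | O-bound allylpalladium enolate from 8 (phosphinooxazoline ligand not drawn) | CC(C)COC1=CC(O[Pd]CC=C)=C(CCC#C[Si](C)(C)C)C(C)(C)C1 | intermediate (not isolated)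
10 | (S)-6-allyl-3-isobutoxy-5,5-dimethyl-6-[4-(trimethylsilyl)but-3-yn-1-yl]cyclohex-2-en-1-one | CC1(C)CC(OCC(C)C)=CC(=O)[C@]1(CC=C)CCC#C[Si](C)(C)C | intermediate
11 | (S)-3-isobutoxy-5,5-dimethyl-6-[(E)-prop-1-en-1-yl]-6-[4-(trimethylsilyl)but-3-yn-1-yl]cyclohex-2-en-1-one | CC1(C)CC(OCC(C)C)=CC(=O)[C@]1(/C=C/C)CCC#C[Si](C)(C)C | intermediate
12 | (6R)-6-(1,2-dihydroxypropyl)-3-isobutoxy-5,5-dimethyl-6-[4-(trimethylsilyl)but-3-yn-1-yl]cyclohex-2-en-1-one (mixture at the two carbinol carbons) | CC1(C)CC(OCC(C)C)=CC(=O)[C@]1(C(O)C(C)O)CCC#C[Si](C)(C)C | intermediate (not isolated)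
13 | (R)-4-isobutoxy-6,6-dimethyl-2-oxo-1-[4-(trimethylsilyl)but-3-yn-1-yl]cyclohex-3-ene-1-carbaldehyde | CC1(C)CC(OCC(C)C)=CC(=O)[C@]1(C=O)CCC#C[Si](C)(C)C | intermediate
14 | (R)-6-ethynyl-3-isobutoxy-5,5-dimethyl-6-[4-(trimethylsilyl)but-3-yn-1-yl]cyclohex-2-en-1-one | CC1(C)CC(OCC(C)C)=CC(=O)[C@]1(C#C)CCC#C[Si](C)(C)C | intermediate (not isolated)
15 | (R)-4-ethynyl-5,5-dimethyl-4-[4-(trimethylsilyl)but-3-yn-1-yl]cyclohexane-1,3-dione | CC1(C)CC(=O)CC(=O)[C@]1(C#C)CCC#C[Si](C)(C)C | intermediate
16 | (R)-6-ethynyl-5,5-dimethyl-3-[(triisopropylsilyl)oxy]-6-[4-(trimethylsilyl)but-3-yn-1-yl]cyclohex-2-en-1-one | CC1(C)CC(O[Si](C(C)C)(C(C)C)C(C)C)=CC(=O)[C@]1(C#C)CCC#C[Si](C)(C)C | intermediate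
17 | (1S,6R)-6-ethynyl-1,5,5-trimethyl-3-[(triisopropylsilyl)oxy]-6-[4-(trimethylsilyl)but-3-yn-1-yl]cyclohex-2-en-1-ol | CC1(C)CC(O[Si](C(C)C)(C(C)C)C(C)C)=C[C@](C)(O)[C@]1(C#C)CCC#C[Si](C)(C)C | intermediate (not isolated)
18 | (3S,4R)-4-ethynyl-3-hydroxy-3,5,5-trimethyl-4-[4-(trimethylsilyl)but-3-yn-1-yl]cyclohexan-1-one | CC1(C)CC(=O)C[C@](C)(O)[C@]1(C#C)CCC#C[Si](C)(C)C | intermediate
19 | (3S,4R)-3-hydroxy-4-(iodoethynyl)-3,5,5-trimethyl-4-[4-(trimethylsilyl)but-3-yn-1-yl]cyclohexan-1-one | CC1(C)CC(=O)C[C@](C)(O)[C@]1(C#CI)CCC#C[Si](C)(C)C | intermediate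
20 | (3S,4S)-3-hydroxy-4-[(Z)-2-iodoethenyl]-3,5,5-trimethyl-4-[4-(trimethylsilyl)but-3-yn-1-yl]cyclohexan-1-one (key-step precursor) | CC1(C)CC(=O)C[C@](C)(O)[C@]1(/C=C\I)CCC#C[Si](C)(C)C | intermediate
21 | C8 alkenylpalladium iodide from 20 (oxidative addition complex; PPh3 ligands not drawn) | CC1(C)CC(=O)C[C@](C)(O)[C@]1(/C=C\[Pd]I)CCC#C[Si](C)(C)C | intermediate (not isolated)
22 | spirocyclic dienylpalladium iodide, Pd on C12 cis to C8 (PPh3 ligands not drawn) | CC1(C)CC(=O)C[C@](C)(O)[C@@]12C=C/C(=C(/[Si](C)(C)C)\[Pd]I)CC2 | intermediate (not isolated)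
23 | spirocyclic dienylpalladium hydride (PPh3 ligands not drawn) | CC1(C)CC(=O)C[C@](C)(O)[C@@]12C=C/C(=C(/[Si](C)(C)C)\[PdH])CC2 | intermediate (not isolated)
24 | (5S,6S)-5-hydroxy-1,1,5-trimethyl-9-[(E)-(trimethylsilyl)methylidene]spiro[5.5]undec-7-en-3-one (key-step product) | CC1(C)CC(=O)C[C@](C)(O)[C@@]12C=C/C(=C/[Si](C)(C)C)CC2 | intermediate
25 | (5S,6S)-9-[(E)-bromomethylidene]-5-hydroxy-1,1,5-trimethylspiro[5.5]undec-7-en-3-one | CC1(C)CC(=O)C[C@](C)(O)[C@@]12C=C/C(=C/Br)CC2 | intermediate
26 | (3S,5S,6S)-9-[(E)-bromomethylidene]-1,1,5-trimethylspiro[5.5]undec-7-ene-3,5-diol | CC1(C)C[C@H](O)C[C@](C)(O)[C@@]12C=C/C(=C/Br)CC2 | intermediate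
27 | C3 alkoxytriphenylphosphonium bromide of 26 | CC1(C)C[C@H](O[P+](c3ccccc3)(c4ccccc4)c5ccccc5)C[C@](C)(O)[C@@]12C=C/C(=C/Br)CC2.[Br-] | intermediate (not isolated)
28 | (3R,5S,6S)-3-bromo-9-[(E)-bromomethylidene]-1,1,5-trimethylspiro[5.5]undec-7-en-5-ol | CC1(C)C[C@@H](Br)C[C@](C)(O)[C@@]12C=C/C(=C/Br)CC2 | target

**Step count and risks**

Total step count: 16. Longest linear sequence: 15 steps (steps 1 and 3–16, from 1 to 28); step 2 is a one-step side branch.

Steps most likely to fail:

- **Step 13.** Hydride transfer to the C8 alkenylpalladium could run ahead of ring closure, or the α-silyl alkenylpalladium could lose its geometry before hydride capture. The fallback closes ring B by anionic carbometallation. Precursor 20 would first be reduced with LiBH(s-Bu)3 (THF, −78 °C) to the cis-diol vinyl iodide F1. After deprotonation of both hydroxyls with MeLi, iodine–lithium exchange with t-BuLi (Et2O/pentane, −78 °C) and warming with TMEDA should bring about a syn 6-exo-dig addition of the C8 vinyllithium to the silylalkyne. Protonation of the α-silyl alkenyllithium with methanol would give the (E)-dienylsilane diol F2. NBS in MeCN then leads to bromodiene diol 26, where the route is rejoined before step 16.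

- **Step 14.** Bromine could bridge and add across C9=C12, and elimination from the adduct would invert or scramble the alkene geometry. The fallback brings the halogen in by a relay. Iododesilylation of 24 with N-iodosuccinimide in hexafluoroisopropanol should give the (E)-iodide F3 with retention. Pd(PPh3)4 with Me3SnSnMe3 would convert it into the (E)-stannane F4. Stereoretentive bromodestannylation with NBS returns bromodiene 25.

- **Step 10.** The methyl reagent could show poor facial selectivity at C5 or attack silicon.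

Further compounds
F1 | step 13 | (1S,3S,4S)-4-[(Z)-2-iodoethenyl]-3,5,5-trimethyl-4-[4-(trimethylsilyl)but-3-yn-1-yl]cyclohexane-1,3-diol (cis-diol) | CC1(C)C[C@H](O)C[C@](C)(O)[C@]1(/C=C\I)CCC#C[Si](C)(C)C
F2 | step 13 | (3S,5S,6S)-1,1,5-trimethyl-9-[(E)-(trimethylsilyl)methylidene]spiro[5.5]undec-7-ene-3,5-diol | CC1(C)C[C@H](O)C[C@](C)(O)[C@@]12C=C/C(=C/[Si](C)(C)C)CC2
F3 | step 14 | (5S,6S)-5-hydroxy-9-[(E)-iodomethylidene]-1,1,5-trimethylspiro[5.5]undec-7-en-3-one | CC1(C)CC(=O)C[C@](C)(O)[C@@]12C=C/C(=C/I)CC2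
F4 | step 14 | (5S,6S)-5-hydroxy-1,1,5-trimethyl-9-[(E)-(trimethylstannyl)methylidene]spiro[5.5]undec-7-en-3-one | CC1(C)CC(=O)C[C@](C)(O)[C@@]12C=C/C(=C/[Sn](C)(C)C)CC2
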